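## Retrosynthetic overview

1. The target comes from bis-Weinreb amide acetate 24 (both CHO groups by amide reduction), which comes from opening the trans-fused δ-lactone/cyclononadiene 22 that ties C18 to C19.
2. The nine-membered ring is closed at C3–C4 by an intramolecular B-alkyl Suzuki coupling of a vinyl group with an (E)-vinyl iodide (20); C7=C8 comes from an HWE olefination with (E)-4-iodopent-3-enal.
3. C8–C9 is made by a visible-light radical alkylation of the ketene silyl acetal of δ-lactone 12 with a bromo(phosphono) Weinreb acetamide; this sets C9 and installs the HWE handle.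
4. δ-Lactone 12 comes from Zn fragmentation of the all-trans butyrolactone 8 (the bought stereocentre becomes the vinyl group); 8 comes from (R)-butenolide 2 by Mukaiyama–Michael addition (C1) and enolate alkylation (C10).
5. Ring order: butyrolactone (bought), then δ-valerolactone (stereo-template), then the cyclononadiene (last); both lactones are opened on the way.

Assumption: (R)-5-(hydroxymethyl)furan-2(5H)-one (the enantiomer of the common (S)-butenolide; made from D-glutamic acid) and 5-iodo-2-methylpent-2-ene are bought.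

Atom labels used below: ring C1 (bears the side chain)–C2–C3–C4(Me)=C5–C6–C7=C8(C17)–C9(C18); side chain C10(C19H2O)–C11…

## Route

Step 1
Reactants: 1 (R)-5-(hydroxymethyl)furan-2(5H)-one
Product: 2 (R)-5-{[(tert-butyldimethylsilyl)oxy]methyl}furan-2(5H)-one
Conditions: TBSCl, imidazole, CH2Cl2, 0 °C to rt
Reagents that add atoms: tert-butyldimethylsilyl chloride, CC(C)(C)[Si](C)(C)Cl
Why: Standard silylation of the primary alcohol; the bought stereocentre (future C2, later destroyed) is untouched.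

Step 2
Reactants: 2 (R)-5-{[(tert-butyldimethylsilyl)oxy]methyl}furan-2(5H)-one; 3 tert-butyl[(1-methoxyethenyl)oxy]dimethylsilane
Product: 5 methyl 2-[(2R,3R)-2-{[(tert-butyldimethylsilyl)oxy]methyl}-5-oxooxolan-3-yl]acetate, via lactone silyl ketene acetal 4 (not isolated)
Conditions: TBSOTf (10 mol %), CH2Cl2, −78 °C; then AcOH/H2O/THF, 0 °C
Reagents that add atoms: none
Why: Mukaiyama–Michael addition under non-basic conditions (no γ-deprotonation of the butenolide) delivers the acetate unit to the β-carbon anti to the γ-CH2OTBS group, which sets C1.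

Step 3
Reactants: 5 methyl 2-[(2R,3R)-2-{[(tert-butyldimethylsilyl)oxy]methyl}-5-oxooxolan-3-yl]acetate; 6 5-iodo-2-methylpent-2-ene
Product: 7 methyl 2-[(2R,3R,4R)-2-{[(tert-butyldimethylsilyl)oxy]methyl}-4-(4-methylpent-3-en-1-yl)-5-oxooxolan-3-yl]acetate (all-trans)
Conditions: LDA (1.05 equiv), THF, −78 °C; 6, DMPU, −78 to −20 °C
Reagents that add atoms: none
Why: The lactone α-CH2 is deprotonated in preference to the less acidic acyclic ester, and the enolate is alkylated anti to the adjacent C1 substituent (lactone enolate alkylation), which sets C10.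

Step 4
Reactants: 7 methyl 2-[(2R,3R,4R)-2-{[(tert-butyldimethylsilyl)oxy]methyl}-4-(4-methylpent-3-en-1-yl)-5-oxooxolan-3-yl]acetate
Product: 8 methyl 2-[(2R,3R,4R)-2-(bromomethyl)-4-(4-methylpent-3-en-1-yl)-5-oxooxolan-3-yl]acetate
Conditions: Ph3PBr2, CH2Cl2, rt
Reagents that add atoms: dibromotriphenylphosphorane, BrP(Br)(c1ccccc1)(c1ccccc1)c1ccccc1
Why: Direct Appel-type conversion of a primary TBS ether into the bromide through the alkoxyphosphonium salt; no stereocentre is involved.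

Step 5
Reactants: 8 methyl 2-[(2R,3R,4R)-2-(bromomethyl)-4-(4-methylpent-3-en-1-yl)-5-oxooxolan-3-yl]acetate
Product: 9 (2R,3S)-3-ethenyl-5-methoxy-2-(4-methylpent-3-en-1-yl)-5-oxopentanoic acid
Conditions: activated Zn, EtOH/H2O (9:1), reflux; then dilute HCl
Reagents that add atoms: none
Why: Zinc-mediated reductive β-elimination (Bernet–Vasella-type fragmentation) expels the lactone carboxylate, turning the sacrificial C2 stereocentre into the C2=C3 vinyl group and freeing the C19 acid; C1 and C10 are not touched.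

Step 6
Reactants: 9 (2R,3S)-3-ethenyl-5-methoxy-2-(4-methylpent-3-en-1-yl)-5-oxopentanoic acid
Product: 12 (4S,5R)-4-ethenyl-5-(4-methylpent-3-en-1-yl)oxan-2-one, via mixed carbonic anhydride 10 (not isolated), via hydroxy ester 11 (not isolated)
Conditions: i-BuOCOCl, NMM, THF, −15 °C; NaBH4, THF/H2O, 0 °C; then PPTS, PhMe, 80 °C
Reagents that add atoms: none
Why: Mixed-anhydride activation lets NaBH4 reduce only the acid (ester and alkenes survive), and the δ-hydroxy ester lactonises to the six-membered template with vinyl and homoprenyl groups cis.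

Step 7
Reactants: 13 diethyl [2-(methoxy(methyl)amino)-2-oxoethyl]phosphonate
Product: 14 diethyl [1-bromo-2-(methoxy(methyl)amino)-2-oxoethyl]phosphonate (racemic)
Conditions: NaH, THF, 0 °C; Br2 (1.0 equiv), −78 °C
Reagents that add atoms: bromine, BrBr
Why: Electrophilic bromination of the stabilised phosphonoacetamide anion gives the radical precursor.

Step 8
Reactants: 12 (4S,5R)-4-ethenyl-5-(4-methylpent-3-en-1-yl)oxan-2-one; 14 diethyl [1-bromo-2-(methoxy(methyl)amino)-2-oxoethyl]phosphonate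
Product: 16 diethyl {1-[(3R,4S,5R)-4-ethenyl-5-(4-methylpent-3-en-1-yl)-2-oxooxan-3-yl]-2-(methoxy(methyl)amino)-2-oxoethyl}phosphonate (both epimers at the phosphonate carbon), via ketene silyl acetal 15 (not isolated)
Conditions: LDA, THF, −78 °C; TBSCl, DMPU, −78 to 0 °C; evaporate; 14 (1.5 equiv), fac-Ir(ppy)3 (1 mol %), MeCN, 450 nm LEDs, rt
Reagents that add atoms: none
Why: Proposed new method: excited Ir(III) reduces the C–Br bond of 14 to an electrophilic phosphonoacetamide radical, which adds to the electron-rich ketene silyl acetal at C9 from the face opposite the cis vinyl and homoprenyl groups (setting C9 trans to C1), and the resulting α,α-dioxy radical is oxidised by Ir(IV) and loses the silyl group to bromide; the closest known reaction type is the photoredox radical–polar crossover α-alkylation of enol silanes with bromomalonates, not yet shown for a lactone ketene acetal with an α-bromo phosphonoacetamide, an electrophile that enolates cannot C-alkylate by SN2 because they attack bromine.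

Step 9
Reactants: 17 pent-3-yn-1-ol
Product: 18 (E)-4-iodopent-3-en-1-ol
Conditions: Cp2Zr(H)Cl (2.5 equiv), THF, 40 °C; I2, 0 °C
Reagents that add atoms: iodine, II
Why: Syn hydrozirconation, equilibrated with excess reagent to put Zr on the methyl-bearing carbon, followed by iodinolysis with retention gives the (E)-vinyl iodide (Schwartz hydrozirconation–iodination).

Step 10
Reactants: 18 (E)-4-iodopent-3-en-1-ol
Product: 19 (E)-4-iodopent-3-enal
Conditions: Dess–Martin periodinane, NaHCO3, CH2Cl2, 0 °C; used at once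
Reagents that add atoms: none
Why: Buffered Dess–Martin oxidation gives the β,γ-unsaturated aldehyde without moving the double bond.

Step 11
Reactants: 16 diethyl {1-[(3R,4S,5R)-4-ethenyl-5-(4-methylpent-3-en-1-yl)-2-oxooxan-3-yl]-2-(methoxy(methyl)amino)-2-oxoethyl}phosphonate; 19 (E)-4-iodopent-3-enal
Product: 20 (2E,5E)-2-[(3S,4S,5R)-4-ethenyl-5-(4-methylpent-3-en-1-yl)-2-oxooxan-3-yl]-6-iodo-N-methoxy-N-methylhepta-2,5-dienamide
Conditions: NaH (1.0 equiv), THF, 0 °C; 19, −78 to 0 °C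
Reagents that add atoms: none
Why: Horner–Wadsworth–Emmons olefination of the phosphonate carbanion (the only site deprotonated by one equivalent of base) gives the trisubstituted C7=C8 alkene with C6 trans to the amide carbonyl, as for α-alkyl phosphonoacetates; C9 is untouched.

Step 12
Reactants: 20 (2E,5E)-2-[(3S,4S,5R)-4-ethenyl-5-(4-methylpent-3-en-1-yl)-2-oxooxan-3-yl]-6-iodo-N-methoxy-N-methylhepta-2,5-dienamide
Product: 22 (4R,4aS,7E,10E,11aS)-N-methoxy-N,7-dimethyl-4-(4-methylpent-3-en-1-yl)-1-oxo-1,3,4,4a,5,6,9,11a-octahydrocyclonona[c]pyran-11-carboxamide (cyclononadiene trans-fused to the δ-lactone), via B-alkyl-9-BBN borane 21 (not isolated)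
Conditions: 9-BBN (1.5 equiv), THF, rt; slow addition to Pd(dppf)Cl2 (15 mol %), AsPh3, Cs2CO3, DMF/THF/H2O, 2 mM, 50 °C
Reagents that add atoms: none
Why: 9-BBN hydroborates only the monosubstituted vinyl group, and the intramolecular B-alkyl Suzuki–Miyaura coupling closes the nine-membered ring at C3–C4 with retention of the (E)-vinyl iodide geometry.

Step 13
Reactants: 22 (4R,4aS,7E,10E,11aS)-N-methoxy-N,7-dimethyl-4-(4-methylpent-3-en-1-yl)-1-oxo-1,3,4,4a,5,6,9,11a-octahydrocyclonona[c]pyran-11-carboxamide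
Product: 23 (1S,2E,5E,9S)-9-[(2R)-1-hydroxy-6-methylhept-5-en-2-yl]-N1,N2-dimethoxy-N1,N2,6-trimethylcyclonona-2,5-diene-1,2-dicarboxamide
Conditions: MeNHOMe·HCl, AlMe3, CH2Cl2, 0 °C to rt; Rochelle salt
Reagents that add atoms: N,O-dimethylhydroxylamine hydrochloride, CNOC.Cl
Why: Weinreb aminolysis of the δ-lactone with the aluminium amide frees the C19 alcohol and puts C18 at the same amide level as C17, without basic conditions that could epimerise C9.

Step 14
Reactants: 23 (1S,2E,5E,9S)-9-[(2R)-1-hydroxy-6-methylhept-5-en-2-yl]-N1,N2-dimethoxy-N1,N2,6-trimethylcyclonona-2,5-diene-1,2-dicarboxamide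
Product: 24 (2R)-2-[(1S,2S,3E,6E)-2,3-bis(methoxy(methyl)carbamoyl)-7-methylcyclonona-3,6-dien-1-yl]-6-methylhept-5-en-1-yl acetate
Conditions: Ac2O, pyridine, DMAP (cat.), CH2Cl2, 0 °C, directly on crude 23
Reagents that add atoms: acetic anhydride, CC(=O)OC(C)=O
Why: Acetylation of the only free hydroxyl fixes the C19 acetate before any aldehyde exists, so no lactol can form.

Step 15
Reactants: 24 (2R)-2-[(1S,2S,3E,6E)-2,3-bis(methoxy(methyl)carbamoyl)-7-methylcyclonona-3,6-dien-1-yl]-6-methylhept-5-en-1-yl acetate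
Product: 25 (2R)-2-[(1S,2S,3E,6E)-2,3-diformyl-7-methylcyclonona-3,6-dien-1-yl]-6-methylhept-5-en-1-yl acetate (target)
Conditions: Cp2Zr(H)Cl (4 equiv), THF, rt, 20 min; silica gel/H2O
Reagents that add atoms: none
Why: Schwartz-reagent reduction of both Weinreb amides stops at the zirconated hemiaminal and gives the two aldehydes on neutral work-up, leaving the acetate, the trisubstituted alkenes and the epimerisable C9 alone.

## Compound list

1 | (R)-5-(hydroxymethyl)furan-2(5H)-one | O=C1O[C@@H](CO)C=C1 | starting material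
2 | (R)-5-{[(tert-butyldimethylsilyl)oxy]methyl}furan-2(5H)-one | O=C1O[C@@H](CO[Si](C)(C)C(C)(C)C)C=C1 | intermediate
3 | tert-butyl[(1-methoxyethenyl)oxy]dimethylsilane | C=C(OC)O[Si](C)(C)C(C)(C)C | starting material
4 | methyl 2-[(2R,3R)-5-[(tert-butyldimethylsilyl)oxy]-2-{[(tert-butyldimethylsilyl)oxy]methyl}-2,3-dihydrofuran-3-yl]acetate | COC(=O)C[C@@H]1C=C(O[Si](C)(C)C(C)(C)C)O[C@H]1CO[Si](C)(C)C(C)(C)C | intermediate
5 | methyl 2-[(2R,3R)-2-{[(tert-butyldimethylsilyl)oxy]methyl}-5-oxooxolan-3-yl]acetate | O=C1O[C@@H](CO[Si](C)(C)C(C)(C)C)[C@H](CC(=O)OC)C1 | intermediate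
6 | 5-iodo-2-methylpent-2-ene | ICCC=C(C)C | starting material
7 | methyl 2-[(2R,3R,4R)-2-{[(tert-butyldimethylsilyl)oxy]methyl}-4-(4-methylpent-3-en-1-yl)-5-oxooxolan-3-yl]acetate | O=C1O[C@@H](CO[Si](C)(C)C(C)(C)C)[C@H](CC(=O)OC)[C@H]1CCC=C(C)C | intermediate
8 | methyl 2-[(2R,3R,4R)-2-(bromomethyl)-4-(4-methylpent-3-en-1-yl)-5-oxooxolan-3-yl]acetate | O=C1O[C@@H](CBr)[C@H](CC(=O)OC)[C@H]1CCC=C(C)C | intermediate
9 | (2R,3S)-3-ethenyl-5-methoxy-2-(4-methylpent-3-en-1-yl)-5-oxopentanoic acid | OC(=O)[C@H](CCC=C(C)C)[C@H](C=C)CC(=O)OC | intermediate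
10 | isobutyl carbonic anhydride of acid 9 | CC(C)COC(=O)OC(=O)[C@H](CCC=C(C)C)[C@H](C=C)CC(=O)OC | intermediate
11 | methyl (3S,4R)-3-ethenyl-4-(hydroxymethyl)-8-methylnon-7-enoate | OC[C@H](CCC=C(C)C)[C@H](C=C)CC(=O)OC | intermediate
12 | (4S,5R)-4-ethenyl-5-(4-methylpent-3-en-1-yl)oxan-2-one | O=C1C[C@@H](C=C)[C@@H](CCC=C(C)C)CO1 | intermediate
13 | diethyl [2-(methoxy(methyl)amino)-2-oxoethyl]phosphonate | CCOP(=O)(CC(=O)N(C)OC)OCC | starting material
14 | diethyl [1-bromo-2-(methoxy(methyl)amino)-2-oxoethyl]phosphonate | CCOP(=O)(OCC)C(Br)C(=O)N(C)OC | intermediate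
15 | tert-butyl{[(3R,4S)-4-ethenyl-3-(4-methylpent-3-en-1-yl)-3,4-dihydro-2H-pyran-6-yl]oxy}dimethylsilane | CC(C)(C)[Si](C)(C)OC1=C[C@@H](C=C)[C@@H](CCC=C(C)C)CO1 | intermediate
16 | diethyl {1-[(3R,4S,5R)-4-ethenyl-5-(4-methylpent-3-en-1-yl)-2-oxooxan-3-yl]-2-(methoxy(methyl)amino)-2-oxoethyl}phosphonate | O=C1[C@H](C(P(=O)(OCC)OCC)C(=O)N(C)OC)[C@@H](C=C)[C@@H](CCC=C(C)C)CO1 | intermediate
17 | pent-3-yn-1-ol | CC#CCCO | starting material
18 | (E)-4-iodopent-3-en-1-ol | OCC/C=C(\C)I | intermediate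
19 | (E)-4-iodopent-3-enal | O=CC/C=C(\C)I | intermediate
20 | (2E,5E)-2-[(3S,4S,5R)-4-ethenyl-5-(4-methylpent-3-en-1-yl)-2-oxooxan-3-yl]-6-iodo-N-methoxy-N-methylhepta-2,5-dienamide | O=C1[C@H](/C(=C\C/C=C(\C)I)C(=O)N(C)OC)[C@@H](C=C)[C@@H](CCC=C(C)C)CO1 | intermediate
21 | (2E,5E)-2-[(3S,4S,5R)-4-[2-(9-borabicyclo[3.3.1]nonan-9-yl)ethyl]-5-(4-methylpent-3-en-1-yl)-2-oxooxan-3-yl]-6-iodo-N-methoxy-N-methylhepta-2,5-dienamide | O=C1[C@H](/C(=C\C/C=C(\C)I)C(=O)N(C)OC)[C@@H](CCB2C3CCCC2CCC3)[C@@H](CCC=C(C)C)CO1 | intermediate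
22 | (4R,4aS,7E,10E,11aS)-N-methoxy-N,7-dimethyl-4-(4-methylpent-3-en-1-yl)-1-oxo-1,3,4,4a,5,6,9,11a-octahydrocyclonona[c]pyran-11-carboxamide | O=C2OC[C@H](CCC=C(C)C)[C@@H]1CC/C(C)=C/C/C=C(/C(=O)N(C)OC)[C@H]12 | intermediate
23 | (1S,2E,5E,9S)-9-[(2R)-1-hydroxy-6-methylhept-5-en-2-yl]-N1,N2-dimethoxy-N1,N2,6-trimethylcyclonona-2,5-diene-1,2-dicarboxamide | OC[C@H](CCC=C(C)C)[C@@H]1CC/C(C)=C/C/C=C(/C(=O)N(C)OC)[C@H]1C(=O)N(C)OC | intermediate
24 | (2R)-2-[(1S,2S,3E,6E)-2,3-bis(methoxy(methyl)carbamoyl)-7-methylcyclonona-3,6-dien-1-yl]-6-methylhept-5-en-1-yl acetate | CC(=O)OC[C@H](CCC=C(C)C)[C@@H]1CC/C(C)=C/C/C=C(/C(=O)N(C)OC)[C@H]1C(=O)N(C)OC | intermediate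
25 | (2R)-2-[(1S,2S,3E,6E)-2,3-diformyl-7-methylcyclonona-3,6-dien-1-yl]-6-methylhept-5-en-1-yl acetate | CC(=O)OC[C@H](CCC=C(C)C)[C@@H]1CC/C(C)=C/C/C=C(/C=O)[C@H]1C=O | target

## Step count and risks

Total step count: 15. Longest linear sequence: 12 (steps 1–6, 8, 11–15).

Most likely to fail, step 8 (the proposed new radical alkylation). The ketene acetal may hydrolyse or the radical may add to the other alkenes. The fallback uses known two-electron chemistry: it sets out from 12 and comes back at 16. The lithium enolate of 12 (LDA, THF, −78 °C) is alkylated with 2-bromo-N-methoxy-N-methylacetamide anti to the vinyl group to give 2-[(3R,4S,5R)-4-ethenyl-5-(4-methylpent-3-en-1-yl)-2-oxooxan-3-yl]-N-methoxy-N-methylacetamide F1. Deprotonation at the unhindered amide CH2 (LDA, 2.1 equiv) and C-phosphorylation with diethyl chlorophosphate then gives 16.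

Second, step 11 (HWE of a hindered, fully substituted phosphonate carbanion with an isomerisable β,γ-unsaturated aldehyde; E/Z risk). The fallback replaces the olefination by aldol condensation: it sets out from 12 and comes back at 20. Amide F1 (made as above) is deprotonated at the amide α-carbon (LDA, −78 °C) and added to 19 to give the β-hydroxy amide 2-[(3S,4S,5R)-4-ethenyl-5-(4-methylpent-3-en-1-yl)-2-oxooxan-3-yl]-3-hydroxy-6-iodo-N-methoxy-N-methylhept-5-enamide F2. Mesylation (MsCl, Et3N) and E1cB elimination (DBU) then give 20.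

Third, step 12 (nine-membered ring closure by B-alkyl Suzuki coupling under aqueous base). The fallback moves the ring-closing bond to C7=C8: it sets out from 16 (with 18) and comes back at 22. Hydroboration of 16 with 9-BBN gives the B-alkyl-9-BBN borane of 16 F3. Intermolecular Suzuki coupling with 18 (Pd(dppf)Cl2, K3PO4) gives the (E)-homoallylic alcohol diethyl {1-[(3R,4S,5R)-4-[(E)-6-hydroxy-3-methylhex-3-en-1-yl]-5-(4-methylpent-3-en-1-yl)-2-oxooxan-3-yl]-2-(methoxy(methyl)amino)-2-oxoethyl}phosphonate F4. Dess–Martin oxidation gives the corresponding aldehyde F5. An intramolecular HWE reaction (LiCl, DBU, MeCN, 1 mM) can only give the ring-cis C7=C8 alkene and closes the ring to 22.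

## Further compounds

F1 | step 8 | 2-[(3R,4S,5R)-4-ethenyl-5-(4-methylpent-3-en-1-yl)-2-oxooxan-3-yl]-N-methoxy-N-methylacetamide | O=C1[C@H](CC(=O)N(C)OC)[C@@H](C=C)[C@@H](CCC=C(C)C)CO1
F2 | step 11 | 2-[(3S,4S,5R)-4-ethenyl-5-(4-methylpent-3-en-1-yl)-2-oxooxan-3-yl]-3-hydroxy-6-iodo-N-methoxy-N-methylhept-5-enamide (5E; mixture at C2 and C3 of the chain) | O=C1[C@H](C(C(O)C/C=C(\C)I)C(=O)N(C)OC)[C@@H](C=C)[C@@H](CCC=C(C)C)CO1
F3 | step 12 | diethyl {1-[(3R,4S,5R)-4-[2-(9-borabicyclo[3.3.1]nonan-9-yl)ethyl]-5-(4-methylpent-3-en-1-yl)-2-oxooxan-3-yl]-2-(methoxy(methyl)amino)-2-oxoethyl}phosphonate | O=C1[C@H](C(P(=O)(OCC)OCC)C(=O)N(C)OC)[C@@H](CCB2C3CCCC2CCC3)[C@@H](CCC=C(C)C)CO1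
F4 | step 12 | diethyl {1-[(3R,4S,5R)-4-[(E)-6-hydroxy-3-methylhex-3-en-1-yl]-5-(4-methylpent-3-en-1-yl)-2-oxooxan-3-yl]-2-(methoxy(methyl)amino)-2-oxoethyl}phosphonate | O=C1[C@H](C(P(=O)(OCC)OCC)C(=O)N(C)OC)[C@@H](CC/C(C)=C/CCO)[C@@H](CCC=C(C)C)CO1
F5 | step 12 | diethyl {1-[(3R,4S,5R)-4-[(E)-3-methyl-6-oxohex-3-en-1-yl]-5-(4-methylpent-3-en-1-yl)-2-oxooxan-3-yl]-2-(methoxy(methyl)amino)-2-oxoethyl}phosphonate | O=C1[C@H](C(P(=O)(OCC)OCC)C(=O)N(C)OC)[C@@H](CC/C(C)=C/CC=O)[C@@H](CCC=C(C)C)CO1
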